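Decide to count turnovers: for a dosed monomer, what matters is how many first-order lifetimes fit into the dosing time.

free monomer 2.0 mM (fed, over 2.5 s); transfer agent 0.600 mM; initiator 0.22 mol%; impurity 1.3 µM; time 2.5 s; the fed solution adds 0.20 times the starting volume

- average number of monomer units in a chain (chains begun, living or dead) at 2.5 s
- part of the free monomer that has reacted at 2.5 s

- charges are per starting volume, the dose included; the dosed solution carries all of it
- the average divides the monomer in chains by the number of chains begun, living and dead together
- run time (flask): 2.5 s

Call n the turnover count, the first-order rate of monomer loss times the dosing time. At a constant rate under steady dosing, the part left is (one minus e to the minus n) over n. Start from below. The uncatalysed step, constant 0.160 s⁻¹, runs regardless, so n is at least 0.400 and you get a floor for c of 17.6%.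

Now go from above. Growth, constant 1.35 × 10⁵ M⁻¹ s⁻¹, adds its constant times the living ends. Those stay within the surplus initiator, the initiator charge less the impurity, 3.10 µM. The impurity comes first, since the initiator's half-life against it, 0.26 s, is shorter than the dosing time. With that surplus as living ends from the first moment, you get the ceiling turnover count 1.45, and c stays below 47.1%.

Tighten the top. The initiator's own count against arriving monomer, constant 891 M⁻¹ s⁻¹, reaches 2.23, so about 2.77 µM of chains begin, diluted by the feed to 2.30 µM. Living ends rising steadily weigh 0.667 of that final value, so n is 0.919 and I commit to c near 34.6%. What lies above the floor goes into chains, which gives dp near 123.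

The forecast gives c 33.5% and dp 138, inside the bracket , with the consumed monomer “split about evenly between chains and the uncatalysed route”.

The flask gives c 32.1% and dp 131.

    free monomer + initiator → living end + monomer in chains (k1 = 891 M⁻¹ s⁻¹)
    free monomer + living end → monomer in chains + living end, rate k2*[living end]*[free monomer] (k2 = 1.35 × 10⁵ M⁻¹ s⁻¹)
    living end + transfer agent → dead chain (k3 = 341 M⁻¹ s⁻¹)
    free monomer → uncatalysed product (k4 = 0.160 s⁻¹)
    initiator + impurity → spent initiator (k5 = 2.02 × 10⁶ M⁻¹ s⁻¹)

In this flask at 1.25 s, impurity stood at 0.119% and living ends at 9.90 × 10⁻⁴ mM, while the uncatalysed step had taken 4.58% of the monomer and chains 2.26%. By 2.50 s growth had caught up, with chains and uncatalysed product at 16.2% and 16.0%. In the neighbour flask with 0.50 mM of free monomer, the initiator charge of 1.10 µM is less than the impurity, so the subtraction behind the ceiling count 1.45 leaves no surplus there. Yet chains began in that neighbour: with 26% of its impurity left, living ends stood at 4.93 × 10⁻⁵ mM, and c reached 18.1%, more than the floor of 17.6%.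

(The rate constants are made up.)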